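**Plan**
Numbering (also used for all spirocyclic intermediates): spiro[5.5]undecane; ring A = C1 (CMe2), C2 (CHBr), C3 (CHOH), C4, C5 (C=CH2), C6 (spiro); ring B = C6, C7, C8 (C=O), C9 (C(OH)CH2Cl), C10, C11.
Retrosynthetic cuts: C9–CH2Cl (carbenoid addition to a ring-B ketone), C5=CH2 (methylenation), C1–C6 (closure of ring A), C3–C4 (aldol) and the C5–C6 acetyl–ring bond (Stille coupling); Br and Cl come from prenol.
Enabling feature: in ring A the bromine sits on secondary C2 next to the gem-dimethyl carbon C1, which is bonded to spiro C6 carrying C5. The array Br–C2–C1(Me2)–C6–C5 is the footprint of a bromonium ion across C1/C2 opened at C1 by a C5=C6 π bond, here a silyl enol ether (C5 at ketone level as a removable helper).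
Forward: ring B is bought as the enol triflate of a cyclohexanedione monoketal; the chain is built by aldol and 1,4-hydrosilylation; ring A closes in step 7 while ring B is still symmetric; C5 is then methylenated and ring B is desymmetrised and oxidised.
Stereochemistry: C2 from catalytic enantioselective bromochlorination; C3 from a Cornforth-controlled aldol; C6 from chiral lithium amide enolisation of the symmetric ring-B ketone; C9 from substrate control through a temporary C8 silyloxy stereocentre that ends as the C8 ketone.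

Key step: step 7

Assumption: the sense of the chiral-base enolisation in step 10 is taken from 4-tert-butylcyclohexanone, where the (R,R)-amide gives the (S)-enol silane; ring B is taken to sit in the chair with the CMe2 arm equatorial and the C5 arm axial.
Assumption: in step 1 the ligand enantiomer is the one that gives the 2S bromochloride; the enol triflate of 1,4-cyclohexanedione monoethylene ketal is a catalogue compound.

Step 1
Reactants: 1 3-methylbut-2-en-1-ol (prenol)
Product: 2 (2S)-2-bromo-3-chloro-3-methylbutan-1-ol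
Conditions: NBS, ClTi(OiPr)3, chiral tridentate Schiff-base amino-alcohol ligand (20 mol%), hexanes, −20 °C
Reagents that add atoms: N-bromosuccinimide (O=C1CCC(=O)N1Br); chlorotitanium triisopropoxide (CC(C)O[Ti](Cl)(OC(C)C)OC(C)C)
Why: Catalytic enantioselective bromochlorination of an allylic alcohol, in which the titanium-bound alkoxide and ligand direct Br+ to one alkene face and chloride opens the bromonium ion anti at the tertiary (Markovnikov) carbon, should set the bromine-bearing centre as 2S.

Step 2
Reactants: 2 (2S)-2-bromo-3-chloro-3-methylbutan-1-ol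
Product: 3 (2S)-2-bromo-3-chloro-3-methylbutanal
Conditions: Dess–Martin periodinane, CH2Cl2, 0 °C; used at once without purification
Reagents that add atoms: none
Why: Dess–Martin oxidation under non-basic conditions should give the configurationally labile α-bromo aldehyde without epimerisation or loss of HCl.

Step 3
Reactants: 4 1,4-dioxaspiro[4.5]dec-7-en-8-yl trifluoromethanesulfonate
Product: 6 1-(1,4-dioxaspiro[4.5]dec-7-en-8-yl)ethan-1-one, via ethoxyvinyl diene 5 (not isolated)
Conditions: tributyl(1-ethoxyvinyl)stannane, Pd(PPh3)4 (5 mol%), LiCl, THF, 65 °C; then 1 M HCl, THF, 0 °C, brief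
Reagents that add atoms: tributyl(1-ethoxyvinyl)stannane (CCCC[Sn](CCCC)(CCCC)C(=C)OCC); water (O)
Why: Stille coupling of an enol triflate with an α-alkoxyvinylstannane followed by hydrolysis of the very acid-labile 2-alkoxydiene is a standard acetyl-anion equivalent, and the dioxolane should survive brief cold dilute acid.

Step 4
Reactants: 6 1-(1,4-dioxaspiro[4.5]dec-7-en-8-yl)ethan-1-one; 3 (2S)-2-bromo-3-chloro-3-methylbutanal
Product: 8 (3S,4S)-4-bromo-5-chloro-3-hydroxy-5-methyl-1-(1,4-dioxaspiro[4.5]dec-7-en-8-yl)hexan-1-one, via lithium dienolate 7 (not isolated)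
Conditions: LiN(iPr)2, THF, −78 °C; then 3, −78 °C; AcOH quench at −78 °C
Reagents that add atoms: none
Why: Kinetic deprotonation of the methyl group gives the cross-conjugated lithium enolate, whose aldol addition to the α-bromo aldehyde should follow the Cornforth (polar Felkin–Anh) model to give the anti bromohydrin, i.e. the 3S carbinol that becomes the ring-A alcohol cis to bromine, while the cold acidic quench prevents epoxide closure.

Step 5
Reactants: 8 (3S,4S)-4-bromo-5-chloro-3-hydroxy-5-methyl-1-(1,4-dioxaspiro[4.5]dec-7-en-8-yl)hexan-1-one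
Product: 9 (3S,4S)-4-bromo-3-[(tert-butyldimethylsilyl)oxy]-5-chloro-5-methyl-1-(1,4-dioxaspiro[4.5]dec-7-en-8-yl)hexan-1-one
Conditions: TBSOTf, 2,6-lutidine, CH2Cl2, −78 to 0 °C
Reagents that add atoms: tert-butyldimethylsilyl trifluoromethanesulfonate (CC(C)(C)[Si](C)(C)OS(=O)(=O)C(F)(F)F)
Why: Silylation with the silyl triflate and a hindered pyridine at low temperature should protect the β-hydroxy ketone without retro-aldol or elimination and gives a non-participating ether for the solvolysis.

Step 6
Reactants: 9 (3S,4S)-4-bromo-3-[(tert-butyldimethylsilyl)oxy]-5-chloro-5-methyl-1-(1,4-dioxaspiro[4.5]dec-7-en-8-yl)hexan-1-one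
Product: 10 8-{(3S,4S)-4-bromo-3-[(tert-butyldimethylsilyl)oxy]-5-chloro-5-methyl-1-[(triethylsilyl)oxy]hexylidene}-1,4-dioxaspiro[4.5]decane
Conditions: Et3SiH, RhCl(PPh3)3 (2 mol%), THF, 50 °C; rapid filtration through Et3N-deactivated silica
Reagents that add atoms: triethylsilane (CC[SiH](CC)CC)
Why: Rhodium-catalysed 1,4-hydrosilylation of an enone with a monohydrosilane should give the tetrasubstituted silyl enol ether regiospecifically (no E/Z issue because ring B is symmetric) under neutral conditions that spare the vicinal bromochloride.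

Step 7
Reactants: 10 8-{(3S,4S)-4-bromo-3-[(tert-butyldimethylsilyl)oxy]-5-chloro-5-methyl-1-[(triethylsilyl)oxy]hexylidene}-1,4-dioxaspiro[4.5]decane
Product: 12 (2R,3S)-2-bromo-3-[(tert-butyldimethylsilyl)oxy]-1,1-dimethylspiro[5.5]undecane-5,9-dione 9-(ethylene ketal), via bromiranium chloride 11 (not isolated)
Conditions: (CF3)2CHOH (HFIP), 2,6-di-tert-butylpyridine, 0 °C to rt
Reagents that add atoms: none
Why: In HFIP the tertiary C–Cl bond should ionise with anchimeric assistance from the neighbouring bromine, so that bromiranium ion 11 forms on the face fixed by the existing C–Br bond; the tetrasubstituted silyl enol ether then attacks the tertiary carbon (future C1) through future C6 from the side opposite to bromine, and the silyl oxocarbenium ion loses Et3SiCl to leave the C5 ketone. The closest known reaction types are the solvolytic generation of bromonium ions from enantioenriched vicinal bromochlorides for bromopolyene cyclisation and the SN1 (Mukaiyama-type) α-tert-alkylation of silyl enol ethers with tertiary halides. Ring A closes in a 6-endo mode with respect to both π components: both bromiranium carbons (C1, C2) and both enol ether carbons (C5, C6) lie in the new six-membered ring, with the C2–Br bond antiperiplanar to the new C1–C6 bond. No new stereocentre has to be controlled, because C6 is not stereogenic while ring B is symmetric and C1 carries two methyl groups, while C2 keeps its configuration since its C–Br bond is never broken and the ring opens at C1, so chair and boat transition states converge on one product. The step needs Markovnikov opening at C1 (not 5-exo attack at C2), C- over O-alkylation, and cyclisation ahead of proton loss, solvent capture or bromine transfer; these should be secured by the cation-stabilising gem-dimethyl carbon, the silicon cap on oxygen, the high π-nucleophilicity of the tetrasubstituted enol ether and the hindered pyridine buffer.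

Step 8
Reactants: 12 (2R,3S)-2-bromo-3-[(tert-butyldimethylsilyl)oxy]-1,1-dimethylspiro[5.5]undecane-5,9-dione 9-(ethylene ketal)
Product: 13 (2R,3S)-2-bromo-3-[(tert-butyldimethylsilyl)oxy]-1,1-dimethyl-5-methylidenespiro[5.5]undecan-9-one ethylene ketal
Conditions: Tebbe reagent Cp2Ti(μ-CH2)(μ-Cl)AlMe2, pyridine (cat.), THF/toluene, −40 to 0 °C
Reagents that add atoms: Tebbe reagent Cp2Ti(μ-CH2)(μ-Cl)AlMe2, drawn with the bridging chloride as a formal chloronium and aluminium as a formal aluminate (C[Al-]1(C)C[Ti]([Cl+]1)(C1C=CC=C1)C1C=CC=C1)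
Why: Tebbe methylenation, in which the Lewis base releases titanocene methylidene that adds to the carbonyl and collapses through an oxatitanacyclobutane, converts hindered, enolisable ketones into 1,1-disubstituted alkenes under non-basic conditions, so the α-quaternary C5 ketone should give the exocyclic methylidene without β-elimination of the silyloxy group while the ketal masks the ring-B carbonyl.

Step 9
Reactants: 13 (2R,3S)-2-bromo-3-[(tert-butyldimethylsilyl)oxy]-1,1-dimethyl-5-methylidenespiro[5.5]undecan-9-one ethylene ketal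
Product: 14 (2R,3S)-2-bromo-3-[(tert-butyldimethylsilyl)oxy]-1,1-dimethyl-5-methylidenespiro[5.5]undecan-9-one
Conditions: PPTS, acetone/H2O, 50 °C
Reagents that add atoms: water (O)
Why: Mild acid-catalysed ketal hydrolysis should unmask the ring-B ketone while the secondary silyl ether and the exocyclic alkene are retained.

Step 10
Reactants: 14 (2R,3S)-2-bromo-3-[(tert-butyldimethylsilyl)oxy]-1,1-dimethyl-5-methylidenespiro[5.5]undecan-9-one
Product: 15 (2R,3S,6R)-2-bromo-3-[(tert-butyldimethylsilyl)oxy]-1,1-dimethyl-5-methylidene-9-[(trimethylsilyl)oxy]spiro[5.5]undec-8-ene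
Conditions: LiN[(S)-CH(CH3)Ph]2 (from the (S,S)-amine and n-BuLi), LiCl, TMSCl (in situ quench), THF, −100 to −78 °C
Reagents that add atoms: chlorotrimethylsilane (C[Si](C)(C)Cl)
Why: Chiral lithium amide deprotonation with in situ silylation (asymmetric enolisation of a 4,4-disubstituted cyclohexanone): with ring B locked in the chair that has the CMe2 arm equatorial, the (S,S)-amide should remove the axial proton at C8 and not the one at C10, so that reagent control makes C6 stereogenic with the R configuration.

Step 11
Reactants: 15 (2R,3S,6R)-2-bromo-3-[(tert-butyldimethylsilyl)oxy]-1,1-dimethyl-5-methylidene-9-[(trimethylsilyl)oxy]spiro[5.5]undec-8-ene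
Product: 17 (2R,3S,6R,8R)-2-bromo-3-[(tert-butyldimethylsilyl)oxy]-1,1-dimethyl-5-methylidene-8-[(trimethylsilyl)oxy]spiro[5.5]undecan-9-one, via silyloxy epoxide 16 (not isolated)
Conditions: dimethyldioxirane (1.05 equiv, acetone solution), CH2Cl2, −78 to 0 °C; then rt; used crude
Reagents that add atoms: dimethyldioxirane (CC1(C)OO1)
Why: Rubottom oxidation, in which dimethyldioxirane should epoxidise the electron-rich silyl enol ether far faster than the 1,1-disubstituted alkene and from the ring-B face anti to the axial C5 arm, after which 1,4-silyl shift in silyloxy epoxide 16 gives the ketone with an equatorial C8 silyloxy group (8R).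

Step 12
Reactants: 17 (2R,3S,6R,8R)-2-bromo-3-[(tert-butyldimethylsilyl)oxy]-1,1-dimethyl-5-methylidene-8-[(trimethylsilyl)oxy]spiro[5.5]undecan-9-one
Product: 19 (2R,3S,6R,8R,9S)-2-bromo-3-[(tert-butyldimethylsilyl)oxy]-9-(chloromethyl)-1,1-dimethyl-5-methylidenespiro[5.5]undecane-8,9-diol, via chlorohydrin trimethylsilyl ether 18 (not isolated)
Conditions: ICH2Cl, MeLi·LiBr, THF/Et2O, −78 °C; AcOH quench at −78 °C; then citric acid, MeOH, 0 °C
Reagents that add atoms: chloroiodomethane (ClCI)
Why: Halomethyl carbenoid addition, in which chloromethyllithium made in situ by iodine–lithium exchange should add to the unhindered C9 ketone along the equatorial trajectory, trans to the neighbouring equatorial silyloxy group of the locked chair, to give the axial tertiary alcohol with the chloromethyl group cis to the C5 arm (9S), the cold acidic quench keeping the chlorohydrin from closing to an epoxide and methanolic citric acid removing only the trimethylsilyl group.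

Step 13
Reactants: 19 (2R,3S,6R,8R,9S)-2-bromo-3-[(tert-butyldimethylsilyl)oxy]-9-(chloromethyl)-1,1-dimethyl-5-methylidenespiro[5.5]undecane-8,9-diol
Product: 20 (2R,3S,6R,9S)-2-bromo-3-[(tert-butyldimethylsilyl)oxy]-9-(chloromethyl)-9-hydroxy-1,1-dimethyl-5-methylidenespiro[5.5]undecan-8-one
Conditions: Dess–Martin periodinane, CH2Cl2, 0 °C to rt
Reagents that add atoms: none
Why: Dess–Martin oxidation of the secondary hydroxyl of a secondary/tertiary 1,2-diol should give the α-hydroxy ketone without C–C cleavage and without base that could close the chlorohydrin, and it removes the temporary C8 stereocentre.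

Step 14
Reactants: 20 (2R,3S,6R,9S)-2-bromo-3-[(tert-butyldimethylsilyl)oxy]-9-(chloromethyl)-9-hydroxy-1,1-dimethyl-5-methylidenespiro[5.5]undecan-8-one
Product: 21 (2R,3S,6R,9S)-2-bromo-9-(chloromethyl)-3,9-dihydroxy-1,1-dimethyl-5-methylidenespiro[5.5]undecan-8-one
Conditions: HF·pyridine, THF/pyridine, 0 °C to rt
Reagents that add atoms: none
Why: Acidic fluoride cleavage of the secondary silyl ether, with no base present that could turn the chlorohydrin into an epoxide, should release the target with all four stereocentres untouched.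

**Compound list**
1 | 3-methylbut-2-en-1-ol (prenol) | CC(C)=CCO | starting material
2 | (2S)-2-bromo-3-chloro-3-methylbutan-1-ol | OC[C@H](Br)C(C)(C)Cl | intermediate
3 | (2S)-2-bromo-3-chloro-3-methylbutanal | O=C[C@H](Br)C(C)(C)Cl | intermediate
4 | 1,4-dioxaspiro[4.5]dec-7-en-8-yl trifluoromethanesulfonate | O=S(=O)(OC1=CCC2(CC1)OCCO2)C(F)(F)F | starting material
5 | 8-(1-ethoxyethenyl)-1,4-dioxaspiro[4.5]dec-7-ene (ethoxyvinyl diene) | CCOC(=C)C1=CCC2(CC1)OCCO2 | intermediate
6 | 1-(1,4-dioxaspiro[4.5]dec-7-en-8-yl)ethan-1-one | CC(=O)C1=CCC2(CC1)OCCO2 | intermediate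
7 | lithium 1-(1,4-dioxaspiro[4.5]dec-7-en-8-yl)ethen-1-olate (lithium dienolate) | [Li]OC(=C)C1=CCC2(CC1)OCCO2 | intermediate
8 | (3S,4S)-4-bromo-5-chloro-3-hydroxy-5-methyl-1-(1,4-dioxaspiro[4.5]dec-7-en-8-yl)hexan-1-one | O=C(C[C@H](O)[C@H](Br)C(C)(C)Cl)C1=CCC2(CC1)OCCO2 | intermediate
9 | (3S,4S)-4-bromo-3-[(tert-butyldimethylsilyl)oxy]-5-chloro-5-methyl-1-(1,4-dioxaspiro[4.5]dec-7-en-8-yl)hexan-1-one | O=C(C[C@H](O[Si](C)(C)C(C)(C)C)[C@H](Br)C(C)(C)Cl)C1=CCC2(CC1)OCCO2 | intermediate
10 | 8-{(3S,4S)-4-bromo-3-[(tert-butyldimethylsilyl)oxy]-5-chloro-5-methyl-1-[(triethylsilyl)oxy]hexylidene}-1,4-dioxaspiro[4.5]decane | CC[Si](CC)(CC)OC(C[C@H](O[Si](C)(C)C(C)(C)C)[C@H](Br)C(C)(C)Cl)=C1CCC2(CC1)OCCO2 | intermediate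
11 | bromiranium chloride formed from 10 by loss of chloride, bromine bridging the former CHBr and CCl carbons, configuration at the CHBr carbon unchanged | CC[Si](CC)(CC)OC(C[C@H](O[Si](C)(C)C(C)(C)C)[C@@H]1[Br+]C1(C)C)=C1CCC2(CC1)OCCO2.[Cl-] | intermediate
12 | (2R,3S)-2-bromo-3-[(tert-butyldimethylsilyl)oxy]-1,1-dimethylspiro[5.5]undecane-5,9-dione 9-(ethylene ketal) | O=C1C[C@H](O[Si](C)(C)C(C)(C)C)[C@H](Br)C(C)(C)C12CCC3(CC2)OCCO3 | intermediate
13 | (2R,3S)-2-bromo-3-[(tert-butyldimethylsilyl)oxy]-1,1-dimethyl-5-methylidenespiro[5.5]undecan-9-one ethylene ketal | C=C1C[C@H](O[Si](C)(C)C(C)(C)C)[C@H](Br)C(C)(C)C12CCC3(CC2)OCCO3 | intermediate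
14 | (2R,3S)-2-bromo-3-[(tert-butyldimethylsilyl)oxy]-1,1-dimethyl-5-methylidenespiro[5.5]undecan-9-one | C=C1C[C@H](O[Si](C)(C)C(C)(C)C)[C@H](Br)C(C)(C)C12CCC(=O)CC2 | intermediate
15 | (2R,3S,6R)-2-bromo-3-[(tert-butyldimethylsilyl)oxy]-1,1-dimethyl-5-methylidene-9-[(trimethylsilyl)oxy]spiro[5.5]undec-8-ene | C=C1C[C@H](O[Si](C)(C)C(C)(C)C)[C@H](Br)C(C)(C)[C@@]12CCC(O[Si](C)(C)C)=CC2 | intermediate
16 | 8,9-epoxide of 15 (silyloxy epoxide), oxirane oxygen on the ring-B face opposite to the C5 arm | C=C1C[C@H](O[Si](C)(C)C(C)(C)C)[C@H](Br)C(C)(C)[C@@]12CC[C@]3(O[Si](C)(C)C)O[C@@H]3C2 | intermediate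
17 | (2R,3S,6R,8R)-2-bromo-3-[(tert-butyldimethylsilyl)oxy]-1,1-dimethyl-5-methylidene-8-[(trimethylsilyl)oxy]spiro[5.5]undecan-9-one | C=C1C[C@H](O[Si](C)(C)C(C)(C)C)[C@H](Br)C(C)(C)[C@@]12CCC(=O)[C@H](O[Si](C)(C)C)C2 | intermediate
18 | (2R,3S,6R,8R,9S)-2-bromo-3-[(tert-butyldimethylsilyl)oxy]-9-(chloromethyl)-1,1-dimethyl-5-methylidene-8-[(trimethylsilyl)oxy]spiro[5.5]undecan-9-ol (chlorohydrin trimethylsilyl ether) | C=C1C[C@H](O[Si](C)(C)C(C)(C)C)[C@H](Br)C(C)(C)[C@@]12CC[C@@](O)(CCl)[C@H](O[Si](C)(C)C)C2 | intermediate
19 | (2R,3S,6R,8R,9S)-2-bromo-3-[(tert-butyldimethylsilyl)oxy]-9-(chloromethyl)-1,1-dimethyl-5-methylidenespiro[5.5]undecane-8,9-diol | C=C1C[C@H](O[Si](C)(C)C(C)(C)C)[C@H](Br)C(C)(C)[C@@]12CC[C@@](O)(CCl)[C@H](O)C2 | intermediate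
20 | (2R,3S,6R,9S)-2-bromo-3-[(tert-butyldimethylsilyl)oxy]-9-(chloromethyl)-9-hydroxy-1,1-dimethyl-5-methylidenespiro[5.5]undecan-8-one | C=C1C[C@H](O[Si](C)(C)C(C)(C)C)[C@H](Br)C(C)(C)[C@@]12CC[C@@](O)(CCl)C(=O)C2 | intermediate
21 | (2R,3S,6R,9S)-2-bromo-9-(chloromethyl)-3,9-dihydroxy-1,1-dimethyl-5-methylidenespiro[5.5]undecan-8-one | C=C1C[C@H](O)[C@H](Br)C(C)(C)[C@@]12CC[C@@](O)(CCl)C(=O)C2 | target

Total step count: 14
Longest linear sequence: 13 steps (steps 1, 2 and 4 to 14, from prenol)

**Steps most likely to fail**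

Step 7. The triethylsilyl enol ether may be protodesilylated by HFIP before the chloride ionises; the free ketone could then capture the cation through oxygen, or the cation could lose a proton or take up solvent. The closure may also be slowed by the 1,3-diaxial contact between the C3 silyloxy group and a C1 methyl group in the chair transition state. The fallback replaces the oxygen-bound terminator by a carbon-bound one and sets out from 10. Treatment with CsF and PhNTf2 (DME, rt) should give the enol triflate (3S,4S)-4-bromo-3-[(tert-butyldimethylsilyl)oxy]-5-chloro-1-(1,4-dioxaspiro[4.5]decan-8-ylidene)-5-methylhexyl trifluoromethanesulfonate F1. Kumada-type coupling with Me3SiCH2MgCl and Pd(PPh3)4 (THF, 0 °C to rt) should give the tetrasubstituted allylsilane {(4S,5S)-5-bromo-4-[(tert-butyldimethylsilyl)oxy]-6-chloro-2-(1,4-dioxaspiro[4.5]decan-8-ylidene)-6-methylheptyl}trimethylsilane F2. Solvolysis of F2 in buffered HFIP should then close ring A by an allylsilane-terminated bromonium cyclisation, with loss of the silyl group forming the C5 methylidene directly. The route is rejoined at 13 and step 8 is not needed.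

Step 10. The chiral amide may discriminate poorly between the two ring-B arms, or its access to the axial protons may be hindered by the C5 methylidene lying over ring B; either would give both regioisomeric enol ethers and hence both configurations at C6. The fallback sets out from 14. Dehydrogenation with IBX (DMSO, 70 °C) should give the cross-conjugated dienone (2R,3S)-2-bromo-3-[(tert-butyldimethylsilyl)oxy]-1,1-dimethyl-5-methylidenespiro[5.5]undeca-7,10-dien-9-one F3. An ene-reductase of the Old Yellow Enzyme family (flavin-dependent, NADPH recycled with glucose and glucose dehydrogenase, pH 7 buffer, 30 °C), chosen by screening for reduction of the C10=C11 bond, should reduce one of the two diastereotopic enone double bonds and give (2R,3S,6R)-2-bromo-3-[(tert-butyldimethylsilyl)oxy]-1,1-dimethyl-5-methylidenespiro[5.5]undec-7-en-9-one F4. Conjugate reduction of F4 with LiBH(s-Bu)3 (THF, −78 °C) and trapping of the regiodefined enolate with TMSCl/Et3N should return to the route at 15.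

Step 12. The small carbenoid may show poor facial selectivity (axial against equatorial attack), may decompose before it adds, or its adduct may close to an epoxide. The fallback uses thermodynamically controlled methylene transfer and sets out from 17. Dimethylsulfoxonium methylide (Me3S(O)I, NaH, DMSO, rt; Corey–Chaykovsky epoxidation with equatorial C–C bond formation) should give (2R,3S,6R,8R)-2-bromo-3-[(tert-butyldimethylsilyl)oxy]-1,1-dimethyl-5-methylidene-8-[(trimethylsilyl)oxy]spiro[5.5]undecane-9-spiro-2'-oxirane, oxirane oxygen axial on ring B and trans to the C5 arm, F5. Opening of F5 at the methylene carbon with LiCl/AcOH (THF, rt) should give the chlorohydrin trimethylsilyl ether 18, and citric acid in MeOH, as in step 12, should then remove the trimethylsilyl group and return to the route at 19.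

Further compounds
F1 | step 7 | (3S,4S)-4-bromo-3-[(tert-butyldimethylsilyl)oxy]-5-chloro-1-(1,4-dioxaspiro[4.5]decan-8-ylidene)-5-methylhexyl trifluoromethanesulfonate | O=S(=O)(OC(C[C@H](O[Si](C)(C)C(C)(C)C)[C@H](Br)C(C)(C)Cl)=C1CCC2(CC1)OCCO2)C(F)(F)F
F2 | step 7 | {(4S,5S)-5-bromo-4-[(tert-butyldimethylsilyl)oxy]-6-chloro-2-(1,4-dioxaspiro[4.5]decan-8-ylidene)-6-methylheptyl}trimethylsilane | C[Si](C)(C)CC(C[C@H](O[Si](C)(C)C(C)(C)C)[C@H](Br)C(C)(C)Cl)=C1CCC2(CC1)OCCO2
F3 | step 10 | (2R,3S)-2-bromo-3-[(tert-butyldimethylsilyl)oxy]-1,1-dimethyl-5-methylidenespiro[5.5]undeca-7,10-dien-9-one | C=C1C[C@H](O[Si](C)(C)C(C)(C)C)[C@H](Br)C(C)(C)C12C=CC(=O)C=C2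
F4 | step 10 | (2R,3S,6R)-2-bromo-3-[(tert-butyldimethylsilyl)oxy]-1,1-dimethyl-5-methylidenespiro[5.5]undec-7-en-9-one | C=C1C[C@H](O[Si](C)(C)C(C)(C)C)[C@H](Br)C(C)(C)[C@@]12CCC(=O)C=C2
F5 | step 12 | (2R,3S,6R,8R)-2-bromo-3-[(tert-butyldimethylsilyl)oxy]-1,1-dimethyl-5-methylidene-8-[(trimethylsilyl)oxy]spiro[5.5]undecane-9-spiro-2'-oxirane, oxirane oxygen axial on ring B | C=C1C[C@H](O[Si](C)(C)C(C)(C)C)[C@H](Br)C(C)(C)[C@@]12CC[C@@]3(CO3)[C@H](O[Si](C)(C)C)C2
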